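I decided to reckon the south-west flask by one number and to let each question hang on it.

all flasks: Q 0.44 mM

| run | E | remark | time |
|---|---|---|---|
| south-west | 0.22 M | the very flask that is asked about, followed so far |  |
| west | 0.15 M | run made earlier |  |
| flask | 0.22 M |  | 5.0 h |

| run | time / min | J / % | E / % |
|---|---|---|---|
| south-west | 60.0 | 24.8 | 19.6 |
| south-west | 120 | 31.7 | 0 |
| south-west | 180 | 31.2 | 1.2 |
| south-west | 240 | 34.5 | 1.7 |
| south-west | 300 | 30.5 | 1.2 |
| west | 1.33 | 0.1 | 93.6 |
| west | 4.00 | 1.2 | 81.6 |
| west | 8.00 | 5.7 | 67.0 |
| west | 10.0 | 6.1 | 60.2 |
| west | 15.0 | 10.6 | 46.7 |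

(readings scatter by 1 percentage point)

- teal: change nothing and wait 5.0 h more
- amber: at 5.0 h add Q, 100% of the amount charged, then wait 5.0 h
- blue: at 5.0 h take out 90% of the J then present, then wait 5.0 h

* J, in percent of the E first charged, at 5.0 h
* the remedy with the largest gain of J, or "none" below 2 percentage points (teal / amber / blue / none)
* J present, with what was taken out counted in, in percent of the E first charged, after teal
* J present, with what was taken out counted in, in percent of the E first charged, after blue

- given per volume of solution although it is solid: E
- J that was removed still counts
- at the start none of E is in solution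
- additions bring no volume worth counting

The readings form a ladder of times. On the fastest rung, in the west run, E fell from 93.6% at 1.33 min to 46.7% at 15.0 min, a read half-life of 13.6 min. Meanwhile J per E lost climbed from 0.0652 at 4.00 min to 0.199 at 15.0 min, so I put something between E and J. On the next rung, in the south-west flask, that ratio already read 0.308 at 60.0 min. On the last rung, from 120 min to 300 min, J stayed between 30.5% and 34.5%, with E at 1.7% or less, and I could read no slower rung.

So I carried the balance share φ, J divided by the E that has left the solid, which read 0.323; the usual term for such a yield is thermodynamic control. If J is pulled out and the pool rebalances, the gain goes with φ times the share that is not J, and this product peaks in the symmetric case, an even split of 0.5.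

gain of blue = 90% × φ × (1 − φ) = 20 percentage points

J after blue = φ + gain = 52.0%

Teal added nothing in my reckoning, and I took amber as no gain, which the runs, both at 0.44 mM of Q, could not test.

The forecast gave 32% now, 32% after teal and 51% after blue, with a range of 32% to 55%, and chose blue: “That constancy suggests a fast reversible step”.

The flask gave 32.1% now, 32.1% after teal and 51.8% after blue, so blue gained 20 points, and the forecast stood.

    L ⇌ J (K = 0.660, k = 7.25 × 10⁻⁴ s⁻¹)
    J ⇌ Z (K = 0.420, k = 2.63 × 10⁻⁴ s⁻¹)
    Z + Q ⇌ D + Q, rate k3*[Q]*[Z] forward; the back reaction follows from the equilibrium constant (K = 0.420, k = 1.24 M⁻¹ s⁻¹)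
    D + Q ⇌ L + Q, rate k4*[Q]*[D] forward; the back reaction follows from the equilibrium constant (k = 0.547 M⁻¹ s⁻¹)
    E ⇌ L, rate k5*(cs5 - [L]) while solid is left; crystals form when [L] > cs5 (solubility = 0.120 M, k = 0.00111 s⁻¹)

The relaxation half-life of J and Z by that step alone, both ways together, was 13.0 min, short against the 5.0 h. J stood at 32.3% at 150 min and at 32.1% at 300 min.

The forecast's 32% would be wrong for a larger charge: "now" has moved by 5 points at 0.290 M. In a neighbour flask with [E] of 0.37 M, 33.7% of E stood at 300 min, so φ gave 21.4%. The computed J there was 21.3%.

(The data were generated by integration with constants of no real substance, noise included.)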